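**Plan**
- Feature used: the ketone carbon sits on benzene carbon C1 and a phenol oxygen on the neighbouring C2 (an ortho-hydroxyaryl ketone), the second oxygen is at C4 and C6 is free. C1 and C2 can therefore be the two carbons of an aryne.
- Retrosynthesis: a temporary Br at C6 and a MOM group on O4 are removed, then C(=O)–C1 and C2–O are cut together. This is insertion of 3-bromo-5-(methoxymethoxy)benzyne into the C(=O)–OH bond of the free C17 acid.
- The acid is cut between C2 and the quaternary C3, giving (2E,6E)-farnesyl methyl carbonate and dimethyl malonate.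
- Forward: the aryne precursor is made in two steps from 4-(methoxymethoxy)phenol (one Br exchanged for SiMe3, the other kept beside the future triple bond). The chain runs farnesol → carbonate → allylic alkylation → dealkoxycarbonylation → acid. The fragments are joined by the aryne insertion, then Br and MOM are removed; the benzene ring is bought and no ring is built.
- Stereochemistry: the quaternary centre (3R in the target) comes from ligand control in the iridium-catalysed branched-selective allylic alkylation. The 6E alkene comes from farnesol; neither is touched later.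

Key step: step 7

Remark: 4-(methoxymethoxy)phenol is taken as a catalogue compound; in the iridium step the ligand antipode is the one that leads to the (3R) acid, to be confirmed by correlation.

**Step 1**
Reactants: 1 4-(methoxymethoxy)phenol
Product: 2 2,6-dibromo-4-(methoxymethoxy)phenol
Conditions: NBS (2.05 equiv), i-Pr2NH (10 mol%), CH2Cl2, 0 °C → rt
Reagents that add atoms: N-bromosuccinimide, O=C1CCC(=O)N1Br
Why: Amine-mediated electrophilic aromatic bromination goes ortho to the free phenol (para position blocked), and the neutral medium should spare the MOM acetal.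

**Step 2**
Reactants: 2 2,6-dibromo-4-(methoxymethoxy)phenol
Product: 5 2-bromo-4-(methoxymethoxy)-6-(trimethylsilyl)phenyl trifluoromethanesulfonate, via aryl trimethylsilyl ether 3 (not isolated), via lithium 2-silylphenoxide 4 (not isolated)
Conditions: HN(SiMe3)2, THF, 70 °C, then evaporation; n-BuLi (1.05 equiv), THF, −78 °C; Tf2O (1.2 equiv), −78 °C → rt
Reagents that add atoms: hexamethyldisilazane, C[Si](C)(C)N[Si](C)(C)C; trifluoromethanesulfonic anhydride, O=S(=O)(OS(=O)(=O)C(F)(F)F)C(F)(F)F
Why: O-silylation, bromine–lithium exchange at one of the two equivalent bromines and anionic 1,3 O-to-C silyl migration (retro-Brook rearrangement) should give the ortho-silyl phenoxide, which is triflated to an ortho-silylaryl triflate that keeps the second bromine next to the triflate carbon.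

**Step 3**
Reactants: 6 (2E,6E)-farnesol
Product: 7 methyl (2E,6E)-3,7,11-trimethyldodeca-2,6,10-trien-1-yl carbonate
Conditions: ClCO2Me (1.3 equiv), pyridine, CH2Cl2, 0 °C → rt
Reagents that add atoms: methyl chloroformate, COC(=O)Cl
Why: Carbonate formation by acylation of a primary allylic alcohol with a chloroformate, which leaves the alkene geometry untouched.

**Step 4**
Reactants: 7 methyl (2E,6E)-farnesyl carbonate; 8 dimethyl malonate
Product: 9 dimethyl 2-[(3S,6E)-3,7,11-trimethyldodeca-1,6,10-trien-3-yl]propanedioate
Conditions: [Ir(cod)Cl]2 (2 mol%), chiral BINOL-derived phosphoramidite ligand (4–8 mol%), NaN(SiMe3)2 (2 equiv), ZnI2 (2 equiv), THF, rt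
Reagents that add atoms: none
Why: Iridium-catalysed branched-selective asymmetric allylic alkylation (Tsuji–Trost type) of a trisubstituted allylic carbonate, in which the zinc malonate attacks the more substituted terminus of the η3-allyl complex of trivalent iridium on the face fixed by the ligand, so the quaternary centre (3S in 9) is set by catalyst control together with the E geometry of 7.

**Step 5**
Reactants: 9 dimethyl 2-[(3S,6E)-3,7,11-trimethyldodeca-1,6,10-trien-3-yl]propanedioate
Product: 10 methyl (3R,6E)-3-ethenyl-3,7,11-trimethyldodeca-6,10-dienoate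
Conditions: LiCl (3 equiv), H2O (2 equiv), DMSO, 150 °C
Reagents that add atoms: none
Why: Krapcho dealkoxycarbonylation (chloride demethylation, decarboxylation, protonation) should remove one ester without touching the alkenes or the quaternary centre, which cannot epimerise.

**Step 6**
Reactants: 10 methyl (3R,6E)-3-ethenyl-3,7,11-trimethyldodeca-6,10-dienoate
Product: 11 (3R,6E)-3-ethenyl-3,7,11-trimethyldodeca-6,10-dienoic acid
Conditions: LiOH·H2O (4 equiv), THF/MeOH/H2O, 50 °C; then 1 M HCl
Reagents that add atoms: lithium hydroxide, [Li+].[OH-]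
Why: Ester saponification of a neopentyl-type methyl ester needs gentle heating only, and no stereocentre is at risk.

**Step 7**
Reactants: 11 (3R,6E)-3-ethenyl-3,7,11-trimethyldodeca-6,10-dienoic acid; 5 2-bromo-4-(methoxymethoxy)-6-(trimethylsilyl)phenyl trifluoromethanesulfonate
Product: 13 (3R,6E)-1-[2-bromo-6-hydroxy-4-(methoxymethoxy)phenyl]-3-ethenyl-3,7,11-trimethyldodeca-6,10-dien-1-one, via 3-bromo-5-(methoxymethoxy)benzyne 12 (not isolated)
Conditions: 5 (1.5 equiv, in portions), CsF (4 equiv), THF, 125 °C, sealed tube
Reagents that add atoms: none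
Why: Fluoride attacks silicon in 5 and triflate leaves to give aryne 12; the cesium carboxylate of 11 adds through oxygen to the aryne carbon remote from bromine, and the aryl anion so formed, flanked by the ester oxygen carbon and the C–Br carbon, attacks the ester carbonyl, after which the four-membered alkoxide reopens to the ortho-acyl phenoxide, so the aryne ends up inserted into the C(=O)–O bond. The closest known reaction type is the fluoride-mediated insertion of arynes into the C–O bond of carboxylic acids to give ortho-hydroxyaryl ketones, in mechanism an aryne-triggered anionic Fries-type 1,3 O-to-C acyl shift. The only ring closed is the transient benzoxetene alkoxide, formed by 4-exo-trig attack and opened again at once, so no ring remains in 13. No stereocentre is created, and the quaternary centre, two bonds from the reacting carbonyl and without an acidic hydrogen, should pass unchanged. The step needs regioselectivity (oxygen at C2, acyl at C1), which the bromine beside the triple bond should secure: its inductive pull distorts the aryne so that the distal carbon is the more electrophilic one and the negative charge develops next to C–Br, while the methoxymethoxy group two positions away exerts only a weak opposing bias. It also needs acyl capture to beat protonation of the aryl anion, which the aprotic medium, the high temperature and the excess of 5 favour.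

**Step 8**
Reactants: 13 (3R,6E)-1-[2-bromo-6-hydroxy-4-(methoxymethoxy)phenyl]-3-ethenyl-3,7,11-trimethyldodeca-6,10-dien-1-one
Product: 16 (3R,6E)-3-ethenyl-1-[2-hydroxy-4-(methoxymethoxy)phenyl]-3,7,11-trimethyldodeca-6,10-dien-1-one, via dilithium enolate phenoxide 14 (not isolated), via aryllithium 15 (not isolated)
Conditions: LiN(SiMe3)2 (2.1 equiv), THF, −78 → 0 °C; t-BuLi (4.2 equiv), −78 °C, 15 min; H2O, −78 °C → rt
Reagents that add atoms: none
Why: Bromine–lithium exchange and protonation with the ketone masked in the flask as its lithium enolate should work because at −78 °C the exchange is much faster than addition to the enolate or carbolithiation of the vinyl group, the excess of t-BuLi covering the hexamethyldisilazane set free on enolisation.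

**Step 9**
Reactants: 16 (3R,6E)-3-ethenyl-1-[2-hydroxy-4-(methoxymethoxy)phenyl]-3,7,11-trimethyldodeca-6,10-dien-1-one
Product: 17 (3R,6E)-1-(2,4-dihydroxyphenyl)-3-ethenyl-3,7,11-trimethyldodeca-6,10-dien-1-one
Conditions: 2 M aq. HCl, MeOH, rt → 40 °C
Reagents that add atoms: none
Why: Acid-catalysed acetal cleavage (methanolysis of the MOM ether) should proceed under dilute acid, where the isolated trisubstituted alkenes and the vinyl group are not protonated at a useful rate.

**Compound list**
1 | 4-(methoxymethoxy)phenol | COCOc1ccc(O)cc1 | starting material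
2 | 2,6-dibromo-4-(methoxymethoxy)phenol | COCOc1cc(Br)c(O)c(Br)c1 | intermediate
3 | [2,6-dibromo-4-(methoxymethoxy)phenoxy]trimethylsilane | COCOc1cc(Br)c(O[Si](C)(C)C)c(Br)c1 | intermediate
4 | lithium 2-bromo-4-(methoxymethoxy)-6-(trimethylsilyl)phenoxide | COCOc1cc(Br)c([O-])c([Si](C)(C)C)c1.[Li+] | intermediate
5 | 2-bromo-4-(methoxymethoxy)-6-(trimethylsilyl)phenyl trifluoromethanesulfonate | COCOc1cc(Br)c(OS(=O)(=O)C(F)(F)F)c([Si](C)(C)C)c1 | intermediate
6 | (2E,6E)-farnesol, (2E,6E)-3,7,11-trimethyldodeca-2,6,10-trien-1-ol | OC/C=C(\C)CC/C=C(\C)CCC=C(C)C | starting material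
7 | methyl (2E,6E)-3,7,11-trimethyldodeca-2,6,10-trien-1-yl carbonate | COC(=O)OC/C=C(\C)CC/C=C(\C)CCC=C(C)C | intermediate
8 | dimethyl malonate | COC(=O)CC(=O)OC | starting material
9 | dimethyl 2-[(3S,6E)-3,7,11-trimethyldodeca-1,6,10-trien-3-yl]propanedioate | C=C[C@](C)(CC/C=C(\C)CCC=C(C)C)C(C(=O)OC)C(=O)OC | intermediate
10 | methyl (3R,6E)-3-ethenyl-3,7,11-trimethyldodeca-6,10-dienoate | C=C[C@](C)(CC/C=C(\C)CCC=C(C)C)CC(=O)OC | intermediate
11 | (3R,6E)-3-ethenyl-3,7,11-trimethyldodeca-6,10-dienoic acid | C=C[C@](C)(CC/C=C(\C)CCC=C(C)C)CC(=O)O | intermediate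
12 | 3-bromo-5-(methoxymethoxy)benzyne (triple bond between the former C–OTf and C–SiMe3 carbons, Br on the carbon next to it) | BrC1=CC(OCOC)=CC#C1 | intermediate
13 | (3R,6E)-1-[2-bromo-6-hydroxy-4-(methoxymethoxy)phenyl]-3-ethenyl-3,7,11-trimethyldodeca-6,10-dien-1-one | C=C[C@](C)(CC/C=C(\C)CCC=C(C)C)CC(=O)c1c(O)cc(OCOC)cc1Br | intermediate
14 | dilithium enolate phenoxide of 13 (quaternary centre arranged as in 13, enolate geometry not defined) | C=C[C@](C)(CC/C=C(\C)CCC=C(C)C)C=C([O-])c1c([O-])cc(OCOC)cc1Br.[Li+].[Li+] | intermediate
15 | aryllithium from 14 (Li in place of Br, quaternary centre as in 13) | C=C[C@](C)(CC/C=C(\C)CCC=C(C)C)C=C([O-])c1c([O-])cc(OCOC)cc1[Li].[Li+].[Li+] | intermediate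
16 | (3R,6E)-3-ethenyl-1-[2-hydroxy-4-(methoxymethoxy)phenyl]-3,7,11-trimethyldodeca-6,10-dien-1-one | C=C[C@](C)(CC/C=C(\C)CCC=C(C)C)CC(=O)c1ccc(OCOC)cc1O | intermediate
17 | (3R,6E)-1-(2,4-dihydroxyphenyl)-3-ethenyl-3,7,11-trimethyldodeca-6,10-dien-1-one | C=C[C@](C)(CC/C=C(\C)CCC=C(C)C)CC(=O)c1ccc(O)cc1O | target

**Count**
Total steps: 9. Longest linear sequence: 7 steps (6 → 17, steps 3 to 9); steps 1 and 2 make the aryne precursor in a side branch.

**Steps most likely to fail**

Step 7. The aryl anion may be protonated before it captures the acyl group, so that the reaction stops at the aryl ester. The ortho-bromoaryl anion may also lose bromide, the aryne may undergo ene reactions with the trisubstituted alkenes, and excess aryne may O-arylate the product phenoxide. The fallback builds the ketone by acylation of an aryllithium. It sets out from 10, which with MeNH(OMe)·HCl and i-PrMgCl (THF, −20 °C) should give (3R,6E)-3-ethenyl-N-methoxy-N,3,7,11-tetramethyldodeca-6,10-dienamide F1. Commercial 4-bromoresorcinol with MOMCl and i-Pr2NEt should give 1-bromo-2,4-bis(methoxymethoxy)benzene F2. Bromine–lithium exchange (n-BuLi, THF, −78 °C) turns F2 into [2,4-bis(methoxymethoxy)phenyl]lithium F3, which is acylated by F1 to (3R,6E)-1-[2,4-bis(methoxymethoxy)phenyl]-3-ethenyl-3,7,11-trimethyldodeca-6,10-dien-1-one F4. Aqueous HCl in MeOH removes both MOM groups, and the route is rejoined at 17.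

Step 8. Enolisation of the hindered ketone may be incomplete, which would open the carbonyl to addition of t-BuLi. The aryllithium may also close onto the vinyl group, or lithiation may occur next to the MOM ether. The fallback protects the ketone by a redox detour and sets out from 13. LiAlH4 (THF, 0 °C) should give (3R,6E)-1-[2-bromo-6-hydroxy-4-(methoxymethoxy)phenyl]-3-ethenyl-3,7,11-trimethyldodeca-6,10-dien-1-ol F5 as both epimers at the carbinol carbon. t-BuLi (4.2 equiv, THF, −78 °C) followed by water should give (3R,6E)-3-ethenyl-1-[2-hydroxy-4-(methoxymethoxy)phenyl]-3,7,11-trimethyldodeca-6,10-dien-1-ol F6. MnO2 (CH2Cl2, rt) reoxidises the benzylic alcohol, and the route is rejoined at 16.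

Step 4. Facial discrimination between the methyl group and the long chain at the allyl terminus may be poor. Linear product may form, and syn/anti isomerisation of the allyl complex would erode the enantiomeric purity. The fallback gives up catalytic control and sets out from 6. Johnson–Claisen rearrangement (MeC(OEt)3, cat. EtCO2H, 140 °C) should give racemic ethyl (6E)-3-ethenyl-3,7,11-trimethyldodeca-6,10-dienoate F7. LiOH converts it into racemic (6E)-3-ethenyl-3,7,11-trimethyldodeca-6,10-dienoic acid F8. The enantiomers are separated by preparative chromatography on a chiral stationary phase, and the route is rejoined at 11.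

**Further compounds**
F1 | step 7 | (3R,6E)-3-ethenyl-N-methoxy-N,3,7,11-tetramethyldodeca-6,10-dienamide | C=C[C@](C)(CC/C=C(\C)CCC=C(C)C)CC(=O)N(C)OC
F2 | step 7 | 1-bromo-2,4-bis(methoxymethoxy)benzene | COCOc1ccc(Br)c(OCOC)c1
F3 | step 7 | [2,4-bis(methoxymethoxy)phenyl]lithium | [Li]c1ccc(OCOC)cc1OCOC
F4 | step 7 | (3R,6E)-1-[2,4-bis(methoxymethoxy)phenyl]-3-ethenyl-3,7,11-trimethyldodeca-6,10-dien-1-one | C=C[C@](C)(CC/C=C(\C)CCC=C(C)C)CC(=O)c1ccc(OCOC)cc1OCOC
F5 | step 8 | (3R,6E)-1-[2-bromo-6-hydroxy-4-(methoxymethoxy)phenyl]-3-ethenyl-3,7,11-trimethyldodeca-6,10-dien-1-ol (both epimers at C1) | C=C[C@](C)(CC/C=C(\C)CCC=C(C)C)CC(O)c1c(O)cc(OCOC)cc1Br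
F6 | step 8 | (3R,6E)-3-ethenyl-1-[2-hydroxy-4-(methoxymethoxy)phenyl]-3,7,11-trimethyldodeca-6,10-dien-1-ol (both epimers at C1) | C=C[C@](C)(CC/C=C(\C)CCC=C(C)C)CC(O)c1ccc(OCOC)cc1O
F7 | step 4 | racemic ethyl (6E)-3-ethenyl-3,7,11-trimethyldodeca-6,10-dienoate | C=CC(C)(CC/C=C(\C)CCC=C(C)C)CC(=O)OCC
F8 | step 4 | racemic (6E)-3-ethenyl-3,7,11-trimethyldodeca-6,10-dienoic acid | C=CC(C)(CC/C=C(\C)CCC=C(C)C)CC(=O)O
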